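The disconnection on which everything rests opens the terminal furan-2(5H)-one ring across its C3=C4 double bond and its O1–C5 bond. This exposes ring carbon C4 as a ketone carbonyl and C5 as an electrophilic CH2Cl. The butenolide is therefore annulated last, in one operation, by a formal (3+2) union of a fully elaborated α-chloromethyl dienone with diethylphosphonoacetic acid: carboxylate O-alkylation, then intramolecular Horner–Wadsworth–Emmons olefination. The precursor already carries the (5R)-lactone from the chiral pool, the (Z)-alkylidene unit set by a Still–Gennari-type olefination, and the E-configured chain carved from (2E,6E)-farnesol.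

Key step: step 11

Remark: compounds 1, 6, 16 and 18 are taken as commercial. Compounds 2–4 are racemic at the carbon excised in step 3. Compounds 10–13 are mixtures of C3 epimers, a centre destroyed in step 8.

Step 1
Reactants: 1 (2E,6E)-farnesol
Product: 2 (2E,6E)-10-bromo-3,7,11-trimethyldodeca-2,6-diene-1,11-diol
Conditions: NBS, THF/H2O, 0 °C
Reagents that add atoms: N-bromosuccinimide O=C1CCC(=O)N1Br; water O
Why: Electrophilic bromohydrin formation in aqueous THF should select the terminal trisubstituted alkene (the C2 alkene is inductively deactivated by the allylic hydroxyl and the C6 alkene is shielded in the coiled chain), with Markovnikov attack of water at the tertiary carbon; the new centre is racemic and is excised in step 3.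

Step 2
Reactants: 2 (2E,6E)-10-bromo-3,7,11-trimethyldodeca-2,6-diene-1,11-diol
Product: 3 (2E,6E)-9-(3,3-dimethyloxiran-2-yl)-3,7-dimethylnona-2,6-dien-1-ol (10,11-epoxyfarnesol)
Conditions: K2CO3, MeOH, rt
Reagents that add atoms: none
Why: Intramolecular Williamson etherification, in which the tertiary alkoxide displaces the neighbouring secondary bromide to close the epoxide.

Step 3
Reactants: 3 10,11-epoxyfarnesol
Product: 5 (4E,8E)-10-hydroxy-4,8-dimethyldeca-4,8-dienal, via triol 4 (not isolated)
Conditions: H5IO6, THF/H2O, 0 °C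
Reagents that add atoms: none
Why: Acid-mediated epoxide hydrolysis to the vicinal diol followed by Malaprade glycol cleavage should excise acetone and leave the aldehyde (its oxygen is the former epoxide oxygen), while the isolated alkenes and the allylic alcohol are inert to periodic acid.

Step 4
Reactants: 6 (R)-5-(hydroxymethyl)dihydrofuran-2(3H)-one
Product: 7 (R)-5-oxotetrahydrofuran-2-carbaldehyde
Conditions: IBX, EtOAc, 80 °C; filtration
Reagents that add atoms: none
Why: IBX oxidation of the primary alcohol stops at the aldehyde, and the non-aqueous filtration work-up avoids hydrate formation and leaves the stereocentre untouched.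

Step 5
Reactants: 7 (R)-5-oxotetrahydrofuran-2-carbaldehyde
Product: 8 (R)-5-(2-methylprop-1-en-1-yl)dihydrofuran-2(3H)-one
Conditions: i-PrPPh3I, n-BuLi, THF, 0 °C; then 7, −78 °C → rt
Reagents that add atoms: isopropyltriphenylphosphonium iodide CC(C)[P+](c1ccccc1)(c1ccccc1)c1ccccc1.[I-]
Why: Wittig olefination with the non-stabilised isopropylidene ylide should convert the aldehyde chemoselectively over the lactone carbonyl into the trisubstituted alkene, and at −78 °C olefination should outpace enolisation so that the α-oxygenated centre is retained.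

Step 6
Reactants: 8 (R)-5-(2-methylprop-1-en-1-yl)dihydrofuran-2(3H)-one
Product: 10 diethyl [(5R)-5-(2-methylprop-1-en-1-yl)-2-oxotetrahydrofuran-3-yl]phosphonate (C3 epimers), via enol phosphate 9 (not isolated)
Conditions: LDA, THF, −78 °C; ClP(O)(OEt)2, −78 °C → rt; LDA (2.2 equiv), −78 °C → rt; AcOH
Reagents that add atoms: diethyl chlorophosphate CCOP(=O)(Cl)OCC
Why: O-Phosphorylation of the lactone enolate gives the ketene acetal phosphate, which on further deprotonation should undergo the anionic 1,3-phosphorus shift from oxygen to carbon (vinyl phosphate to β-keto phosphonate rearrangement), driven by formation of the stabilised phosphonate anion; C5 is not involved.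

Step 7
Reactants: 10 diethyl [(5R)-5-(2-methylprop-1-en-1-yl)-2-oxotetrahydrofuran-3-yl]phosphonate
Product: 13 bis(2,2,2-trifluoroethyl) [(5R)-5-(2-methylprop-1-en-1-yl)-2-oxotetrahydrofuran-3-yl]phosphonate (C3 epimers), via bis(trimethylsilyl) phosphonate 11 (not isolated), via phosphonic dichloride 12 (not isolated)
Conditions: TMSBr, pyridine, CH2Cl2, 0 °C → rt; (COCl)2, cat. DMF, CH2Cl2, rt; CF3CH2OH, Et3N, CH2Cl2, 0 °C → rt
Reagents that add atoms: 2,2,2-trifluoroethanol OCC(F)(F)F
Why: McKenna dealkylation, chlorination of the silyl ester with oxalyl chloride/DMF and esterification of the phosphonic dichloride is the standard ester exchange used to make Still–Gennari-type reagents; the pyridine buffer should suppress acid-promoted ionisation of the allylic lactone C–O bond.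

Step 8
Reactants: 5 (4E,8E)-10-hydroxy-4,8-dimethyldeca-4,8-dienal; 13 bis(2,2,2-trifluoroethyl) [(5R)-5-(2-methylprop-1-en-1-yl)-2-oxotetrahydrofuran-3-yl]phosphonate
Product: 14 (3Z,5R)-3-[(4E,8E)-10-hydroxy-4,8-dimethyldeca-4,8-dien-1-ylidene]-5-(2-methylprop-1-en-1-yl)dihydrofuran-2(3H)-one
Conditions: 13, KHMDS, 18-crown-6, THF, −78 °C; then 5, −78 °C → 0 °C
Reagents that add atoms: none
Why: Still–Gennari variant of the HWE olefination: the electron-poor phosphonate with a crown-separated potassium counter-ion should add irreversibly to the unhindered aldehyde and eliminate under kinetic control, placing the chain cis to the lactone carbonyl (Z), while the weakly basic phosphonate anion tolerates the free allylic alcohol and leaves C5 untouched.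

Step 9
Reactants: 14 (3Z,5R)-3-[(4E,8E)-10-hydroxy-4,8-dimethyldeca-4,8-dien-1-ylidene]-5-(2-methylprop-1-en-1-yl)dihydrofuran-2(3H)-one
Product: 15 (2E,6E,10Z)-3,7-dimethyl-10-[(5R)-5-(2-methylprop-1-en-1-yl)-2-oxodihydrofuran-3(2H)-ylidene]deca-2,6-dienal
Conditions: MnO2, CH2Cl2, rt
Reagents that add atoms: none
Why: Manganese dioxide oxidation is selective for the allylic alcohol and should give the enal without touching the alkylidene lactone or scrambling the E-trisubstituted alkene.

Step 10
Reactants: 15 (2E,6E,10Z)-3,7-dimethyl-10-[(5R)-5-(2-methylprop-1-en-1-yl)-2-oxodihydrofuran-3(2H)-ylidene]deca-2,6-dienal; 16 1-chloro-3-(triphenylphosphoranylidene)propan-2-one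
Product: 17 (3Z,5R)-3-[(4E,8E,10E)-13-chloro-4,8-dimethyl-12-oxotrideca-4,8,10-trien-1-ylidene]-5-(2-methylprop-1-en-1-yl)dihydrofuran-2(3H)-one
Conditions: toluene, 80 °C
Reagents that add atoms: none
Why: Wittig olefination with the stabilised keto ylide should give the E-enone under neutral conditions, with the chloromethyl group carried in intact by the reagent and the remote alkylidene lactone inert to the ylide.

Step 11
Reactants: 17 (3Z,5R)-3-[(4E,8E,10E)-13-chloro-4,8-dimethyl-12-oxotrideca-4,8,10-trien-1-ylidene]-5-(2-methylprop-1-en-1-yl)dihydrofuran-2(3H)-one; 18 diethylphosphonoacetic acid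
Product: 20 (3Z,5R)-3-[(4E,8E,10E)-4,8-dimethyl-11-(5-oxo-2,5-dihydrofuran-3-yl)undeca-4,8,10-trien-1-ylidene]-5-(2-methylprop-1-en-1-yl)dihydrofuran-2(3H)-one (target), via keto phosphonoacetate 19 (not isolated)
Conditions: K2CO3, 18-crown-6 (cat.), NaI (cat.), MeCN, 0 °C → rt
Reagents that add atoms: none
Why: The carboxylate of 18 displaces the activated α-keto chloride (SN2, iodide-assisted) to forge the CH2–O bond and give keto phosphonoacetate 19; its doubly activated P–CH2 is then deprotonated by carbonate and adds to the ketone carbonyl, and collapse of the oxaphosphetane expels diethyl phosphate to form the ring C=C. The closest known reaction type is the butenolide annulation of α-hydroxy or α-halo ketones by attachment of a phosphonoacetate followed by intramolecular HWE olefination, run here as a one-pot formal (3+2) annulation. The furanone ring closes in the C–C bond-forming event as a 5-exo-trig addition to the ketone, and the cyclic oxaphosphetane can only deliver the endocyclic cis alkene. No new stereocentre is formed, and the 5R centre of the other lactone is remote and not enolisable under carbonate. The step needs O- over C-alkylation (only the carboxylate is ionised until the ester exists), 1,2- over 1,4- or 1,6-addition to the dienone (five-membered against seven- or nine-membered transition states) and survival of the (Z)-alkylidene lactone, which the mild heterogeneous base and the intramolecular olefination should secure.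

Compound list
1 | (2E,6E)-farnesol | CC(C)=CCC/C(C)=C/CC/C(C)=C/CO | starting material
2 | (2E,6E)-10-bromo-3,7,11-trimethyldodeca-2,6-diene-1,11-diol (racemic at C10) | CC(C)(O)C(Br)CC/C(C)=C/CC/C(C)=C/CO | intermediate
3 | (2E,6E)-9-(3,3-dimethyloxiran-2-yl)-3,7-dimethylnona-2,6-dien-1-ol (racemic) | CC1(C)OC1CC/C(C)=C/CC/C(C)=C/CO | intermediate
4 | (2E,6E)-3,7,11-trimethyldodeca-2,6-diene-1,10,11-triol (not isolated) | CC(C)(O)C(O)CC/C(C)=C/CC/C(C)=C/CO | intermediate
5 | (4E,8E)-10-hydroxy-4,8-dimethyldeca-4,8-dienal | O=CCC/C(C)=C/CC/C(C)=C/CO | intermediate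
6 | (R)-5-(hydroxymethyl)dihydrofuran-2(3H)-one | OC[C@H]1CCC(=O)O1 | starting material
7 | (R)-5-oxotetrahydrofuran-2-carbaldehyde | O=C[C@H]1CCC(=O)O1 | intermediate
8 | (R)-5-(2-methylprop-1-en-1-yl)dihydrofuran-2(3H)-one | CC(C)=C[C@H]1CCC(=O)O1 | intermediate
9 | diethyl (R)-5-(2-methylprop-1-en-1-yl)-4,5-dihydrofuran-2-yl phosphate (not isolated) | CC(C)=C[C@H]1CC=C(OP(=O)(OCC)OCC)O1 | intermediate
10 | diethyl [(5R)-5-(2-methylprop-1-en-1-yl)-2-oxotetrahydrofuran-3-yl]phosphonate (C3 epimers) | CC(C)=C[C@H]1CC(P(=O)(OCC)OCC)C(=O)O1 | intermediate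
11 | bis(trimethylsilyl) [(5R)-5-(2-methylprop-1-en-1-yl)-2-oxotetrahydrofuran-3-yl]phosphonate (not isolated) | CC(C)=C[C@H]1CC(P(=O)(O[Si](C)(C)C)O[Si](C)(C)C)C(=O)O1 | intermediate
12 | [(5R)-5-(2-methylprop-1-en-1-yl)-2-oxotetrahydrofuran-3-yl]phosphonic dichloride (not isolated) | CC(C)=C[C@H]1CC(P(=O)(Cl)Cl)C(=O)O1 | intermediate
13 | bis(2,2,2-trifluoroethyl) [(5R)-5-(2-methylprop-1-en-1-yl)-2-oxotetrahydrofuran-3-yl]phosphonate (C3 epimers) | CC(C)=C[C@H]1CC(P(=O)(OCC(F)(F)F)OCC(F)(F)F)C(=O)O1 | intermediate
14 | (3Z,5R)-3-[(4E,8E)-10-hydroxy-4,8-dimethyldeca-4,8-dien-1-ylidene]-5-(2-methylprop-1-en-1-yl)dihydrofuran-2(3H)-one | CC(C)=C[C@H]1C/C(=C/CC/C(C)=C/CC/C(C)=C/CO)C(=O)O1 | intermediate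
15 | (2E,6E,10Z)-3,7-dimethyl-10-[(5R)-5-(2-methylprop-1-en-1-yl)-2-oxodihydrofuran-3(2H)-ylidene]deca-2,6-dienal | CC(C)=C[C@H]1C/C(=C/CC/C(C)=C/CC/C(C)=C/C=O)C(=O)O1 | intermediate
16 | 1-chloro-3-(triphenylphosphoranylidene)propan-2-one | O=C(CCl)C=P(c1ccccc1)(c1ccccc1)c1ccccc1 | starting material
17 | (3Z,5R)-3-[(4E,8E,10E)-13-chloro-4,8-dimethyl-12-oxotrideca-4,8,10-trien-1-ylidene]-5-(2-methylprop-1-en-1-yl)dihydrofuran-2(3H)-one | CC(C)=C[C@H]1C/C(=C/CC/C(C)=C/CC/C(C)=C/C=C/C(=O)CCl)C(=O)O1 | intermediate
18 | diethylphosphonoacetic acid | CCOP(=O)(CC(=O)O)OCC | starting material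
19 | (diethoxyphosphoryl)acetate ester of the α-hydroxymethyl dienone (17 with Cl replaced by OC(=O)CH2P(O)(OEt)2; not isolated) | CC(C)=C[C@H]1C/C(=C/CC/C(C)=C/CC/C(C)=C/C=C/C(=O)COC(=O)CP(=O)(OCC)OCC)C(=O)O1 | intermediate
20 | (3Z,5R)-3-[(4E,8E,10E)-4,8-dimethyl-11-(5-oxo-2,5-dihydrofuran-3-yl)undeca-4,8,10-trien-1-ylidene]-5-(2-methylprop-1-en-1-yl)dihydrofuran-2(3H)-one | CC(C)=C[C@H]1C/C(=C/CC/C(C)=C/CC/C(C)=C/C=C/C2=CC(=O)OC2)C(=O)O1 | target

Total step count: 11. Longest linear sequence: 8 steps (steps 4–11, from compound 6).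

Steps most likely to fail

Step 8. The risk is loss of kinetic control in the olefination (reversible addition or slow collapse of the adducts on warming), which would erode the Z geometry of the exocyclic alkene. The fallback sets the alkene by a stereospecific elimination and runs from 5 and 8 back to 14. Aldehyde 5 would be silylated (TBSCl, imidazole, CH2Cl2) to (4E,8E)-10-[(tert-butyldimethylsilyl)oxy]-4,8-dimethyldeca-4,8-dienal F1. Aldol addition of the lithium enolate of 8 (LDA, THF, −78 °C) should favour the anti adduct through a closed transition state, since the ring fixes the enolate geometry, and should occur on the face opposite the C5 substituent; chromatographic removal of minor diastereomers would give the (3R,5R,1'R)-anti-aldol adduct F2. Mesylation (MsCl, Et3N, CH2Cl2, 0 °C) would give the methanesulfonate F3. Anti-periplanar elimination (DBU, toluene, 0 °C → rt) should then deliver the (Z)-alkylidene lactone TBS ether F4, and desilylation (TBAF/AcOH, THF) returns to 14.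

Step 11. The risk is diversion of the phosphonate carbanion or the carbonate into conjugate addition or enolisation of the chloromethyl dienone, or base-mediated Z-to-E drift of the alkylidene lactone during the one-pot sequence. The fallback makes the same two bonds in separate, near-neutral operations and runs from 17 to 20. Bromoacetic acid with KHCO3 (DMF, 0 °C) would displace the chloride to give the bromoacetate ester F5. Triphenylphosphine (MeCN, rt) would convert it into the phosphonium bromide F6, and Et3N would then trigger the intramolecular Wittig olefination to 20.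

Step 7. The risk is ionisation of the allylic lactone C5–O bond by the silyl bromide or adventitious acid during the dealkylation and chlorination stages. The fallback introduces the fluorinated phosphorus group at the P(III) level under basic conditions and runs from 8 to 13. The lithium enolate of 8 (LDA, THF, −78 °C) would be C-phosphinylated with bis(2,2,2-trifluoroethyl) phosphorochloridite to give bis(2,2,2-trifluoroethyl) [(5R)-5-(2-methylprop-1-en-1-yl)-2-oxotetrahydrofuran-3-yl]phosphonite F7, and oxidation with t-BuOOH would give 13.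

Further compounds
F1 | step 8 | (4E,8E)-10-[(tert-butyldimethylsilyl)oxy]-4,8-dimethyldeca-4,8-dienal | O=CCC/C(C)=C/CC/C(C)=C/CO[Si](C)(C)C(C)(C)C
F2 | step 8 | (3R,5R)-3-[(1R,4E,8E)-10-[(tert-butyldimethylsilyl)oxy]-1-hydroxy-4,8-dimethyldeca-4,8-dien-1-yl]-5-(2-methylprop-1-en-1-yl)dihydrofuran-2(3H)-one | CC(C)=C[C@H]1C[C@H]([C@H](O)CC/C(C)=C/CC/C(C)=C/CO[Si](C)(C)C(C)(C)C)C(=O)O1
F3 | step 8 | methanesulfonate of F2 | CC(C)=C[C@H]1C[C@H]([C@H](OS(C)(=O)=O)CC/C(C)=C/CC/C(C)=C/CO[Si](C)(C)C(C)(C)C)C(=O)O1
F4 | step 8 | tert-butyldimethylsilyl ether of 14 | CC(C)=C[C@H]1C/C(=C/CC/C(C)=C/CC/C(C)=C/CO[Si](C)(C)C(C)(C)C)C(=O)O1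
F5 | step 11 | bromoacetate ester of the α-hydroxymethyl dienone (17 with Cl replaced by OC(=O)CH2Br) | CC(C)=C[C@H]1C/C(=C/CC/C(C)=C/CC/C(C)=C/C=C/C(=O)COC(=O)CBr)C(=O)O1
F6 | step 11 | triphenylphosphonium bromide derived from F5 | CC(C)=C[C@H]1C/C(=C/CC/C(C)=C/CC/C(C)=C/C=C/C(=O)COC(=O)C[P+](c2ccccc2)(c2ccccc2)c2ccccc2)C(=O)O1.[Br-]
F7 | step 7 | bis(2,2,2-trifluoroethyl) [(5R)-5-(2-methylprop-1-en-1-yl)-2-oxotetrahydrofuran-3-yl]phosphonite | CC(C)=C[C@H]1CC(P(OCC(F)(F)F)OCC(F)(F)F)C(=O)O1
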